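**Plan**
1. Numbering (labdane): ring A = C1–C5 + C10, ring B = C5–C10. C4 bears CH3 and CO2CH3, C10 bears CH3, C8 bears the exocyclic CH2 (C17), and C9 bears the side chain C11–C16 (C13 carbinol, C14=C15 vinyl, C16 CH2OH).
2. Retrosynthesis: the vinyl carbinol goes back to a Sharpless epoxide of a 2-substituted allyl alcohol (C14–C15 cut), C8=C17 to a C8 ketone, and the C3 methylene to a C3 ketone. Both rings are then cut at C1–C10 and C8–C9 to the acyclic aldehyde 17, which is cut at C4–C5 (Ireland–Claisen) and C11–C12 (enolate alkylation).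
3. Enabling feature: C10 is the methyl-bearing quaternary carbon shared by rings A and B and sits between C9 and C1. A trisubstituted C9=C10 alkene can therefore take a C8 acyl radical at C9 (ring B) and pass the radical to C10, which closes ring A on C1, the β-carbon of a C3 vinyl ketone.
4. Forward: bromide 3 + enone 7 → 8 → alcohol 9 → malonate 11 → acid 14 → vinyl ketone 16 → aldehyde 17 → radical bicyclization (ring B first, then ring A) → 19. Then the C3 carbonyl is removed, C8 is methylenated, and epoxidation plus one-carbon homologation give the target.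
5. Stereochemistry: the C9 carbinol (CBS reduction) is relayed to C5 and C4 by a chair Ireland–Claisen rearrangement of a chelation-defined ketene acetal. C10 and the trans ring fusion arise in the cascade, C9 is set thermodynamically through the C8 ketone, and C13 comes from the Sharpless epoxidation.
6. Helpers: the C3 ketone activates C1 and is removed via its tosylhydrazone; the C8 ketone left by the acyl radical becomes C8=C17; a dimethyl acetal masks the C8 aldehyde and a silyl ether the C16 alcohol.

Key step: step 11

Remark: labdane numbering is used for every intermediate, and reagents 6 and 10 are taken as purchasable.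

Step 1
Reactants: 1 2-methylidenepropane-1,3-diol
Product: 2 mono-TBS ether of the diol
Conditions: NaH (1.0 equiv), THF, 0 °C; then TBSCl, 0 → 25 °C
Reagents that add atoms: tert-butyldimethylsilyl chloride, CC(C)(C)[Si](C)(C)Cl
Why: O-silylation of the monosodium alkoxide of a symmetric diol should stop at the mono-ether.

Step 2
Reactants: 2 mono-TBS ether
Product: 3 allylic bromide
Conditions: CBr4, PPh3, CH2Cl2, 0 °C
Reagents that add atoms: carbon tetrabromide, BrC(Br)(Br)Br
Why: The Appel reaction converts the primary allylic alcohol into the bromide under neutral conditions that spare the silyl ether.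

Step 3
Reactants: 4 methyl 4,4-dimethoxybutanoate
Product: 5 4,4-dimethoxybutanal
Conditions: iBu2AlH (1.05 equiv), CH2Cl2, −78 °C; aq. KNaC4H4O6
Reagents that add atoms: none
Why: Partial ester reduction with iBu2AlH at low temperature should stop at the aldehyde because the aluminium hemiacetal is stable until work-up.

Step 4
Reactants: 5 4,4-dimethoxybutanal; 6 3-(triphenylphosphoranylidene)butan-2-one
Product: 7 (E)-7,7-dimethoxy-3-methylhept-3-en-2-one
Conditions: PhMe, 90 °C
Reagents that add atoms: none
Why: Wittig olefination with an acyl-stabilized α-methyl ylide should give the (E)-trisubstituted enone under thermodynamic control.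

Step 5
Reactants: 7 (E)-methyl enone; 3 allylic bromide
Product: 8 (E)-enone carrying the C11–C16 chain
Conditions: LiN(iPr)2, THF, −78 °C; then 3, DMPU, −78 → −30 °C
Reagents that add atoms: none
Why: Kinetic deprotonation at the α′-methyl group gives the cross-conjugated enolate, whose SN2 alkylation by the reactive allylic bromide forms the C11–C12 bond.

Step 6
Reactants: 8 (E)-enone
Product: 9 (5R,6E)-allylic alcohol (carbinol carbon = C9 of the target)
Conditions: (S)-2-methyl-CBS-oxazaborolidine (20 mol%), catecholborane, PhMe, −78 °C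
Reagents that add atoms: none
Why: In the Corey–Bakshi–Shibata reduction the α-methylalkenyl group acts as the large substituent, so the (S)-catalyst should deliver hydride to give the (R)-carbinol, and catecholborane does not hydroborate the alkenes at this temperature.

Step 7
Reactants: 9 (R)-allylic alcohol; 10 monomethyl methylmalonate
Product: 11 allyl methyl methylmalonate
Conditions: DCC, DMAP (cat.), CH2Cl2, 0 → 25 °C
Reagents that add atoms: none
Why: Steglich esterification acylates the secondary allylic alcohol without touching its stereocentre; the malonate carbon is enolized in the next step, so its configuration is irrelevant.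

Step 8
Reactants: 11 allyl methyl methylmalonate
Product: 14 malonic half-acid with C4 and C5 set, via silyl ketene acetal 12 (not isolated), via trimethylsilyl ester 13 (not isolated)
Conditions: LiN(SiMe3)2, THF, −78 °C; Me3SiCl, Et3N; PhMe, −78 → 90 °C; then MeOH/H2O, pH 5 buffer
Reagents that add atoms: trimethylsilyl chloride, C[Si](C)(C)Cl (silicon of 12 and 13 only)
Why: Ireland–Claisen rearrangement: the lithium-chelated malonate enolate is silylated with CO2CH3 cis to OSiMe3, and a chair transition state on the (E)-allyl unit with the C9 substituent equatorial transfers the carbinol chirality to C5, sets C4 (CO2CH3 syn to the C6 chain) and leaves an (E)-C9=C10 alkene.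

Step 9
Reactants: 14 malonic half-acid
Product: 16 vinyl ketone (C3 ketone with C1=C2), via acid chloride 15 (not isolated)
Conditions: 1-chloro-N,N,2-trimethylprop-1-en-1-amine, CH2Cl2, 0 °C; then CH2=CHMgBr (1.05 equiv), CuI (10 mol%), THF, −78 °C
Reagents that add atoms: 1-chloro-N,N,2-trimethylprop-1-en-1-amine, CC(C)=C(Cl)N(C)C (chlorine of 15 only); vinylmagnesium bromide, C=C[Mg]Br
Why: Neutral acid-chloride formation followed by copper-catalysed acylation of the Grignard reagent should give the ketone without attack on the hindered methyl ester, the acetal or the silyl ether.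

Step 10
Reactants: 16 vinyl ketone acetal
Product: 17 acyclic aldehyde (cascade precursor)
Conditions: pyridinium p-toluenesulfonate (cat.), acetone/H2O, 40 °C
Reagents that add atoms: water, O
Why: Mild acid-catalysed acetal hydrolysis frees the C8 aldehyde while the primary silyl ether and the vinyl ketone survive.

Step 11
Reactants: 17 acyclic aldehyde
Product: 19 trans-decalin 3,8-diketone, via C9-epimeric diketone 18 (not isolated)
Conditions: tert-dodecanethiol (0.2 equiv, slow addition), 1,1′-azobis(cyclohexanecarbonitrile) (0.3 equiv, in portions), PhCl (0.005 M), 100 °C; then DBU, PhMe, 25 °C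
Reagents that add atoms: none
Why: Proposed new method: a thiyl radical abstracts the aldehydic hydrogen of 17, the C8 acyl radical adds 6-endo-trig to C9 of the C9=C10 alkene (ring B), the resulting tertiary C10 radical adds 6-endo-trig to C1 of the C3 vinyl ketone (ring A, the C1–C10 bond), and the α-keto radical at C2 takes hydrogen from the thiol or from a further aldehyde to carry the chain. The closest known reaction types are acyl-radical polyene cascades started from acyl selenides with tin hydride and the thiol-catalysed acyl-radical cyclization of alkenals; what is new is their combination with an enone terminus on a chain branched at C5. Both rings close through chair-like transition states, and in the second closure the C5 substituent (quaternary C4) lies equatorial on ring B while C1 bonds to C10 so that the new bond is equatorial and the C10 methyl axial and anti to C5–H, which gives the trans fusion as in the second ring closure of radical polyene cyclizations. C4 and C5 are already in place from the Ireland–Claisen rearrangement of step 8, and C9 is formed in the first closure and then equilibrated by DBU through the C8 ketone enolate to the equatorial side chain, so its kinetic outcome does not matter. The step needs 6-endo over 5-exo closure, secured by the methyl group on C10 and by the polarization of the enone whose β-carbon is C1, and it needs the C10 radical to prefer the enone over the unactivated side-chain alkene, secured by the nucleophilic-radical/electron-poor-acceptor pairing; high dilution and slow thiol addition limit premature hydrogen transfer to the C10 radical.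

Step 12
Reactants: 19 3,8-diketone
Product: 20 C3 mono-tosylhydrazone
Conditions: TsNHNH2 (1.05 equiv), EtOH, 25 → 50 °C
Reagents that add atoms: p-toluenesulfonyl hydrazide, Cc1ccc(cc1)S(=O)(=O)NN
Why: Hydrazone condensation should occur at C3, the more electrophilic β-keto-ester carbonyl with an open axial face, rather than at C8, which is flanked by the C9 side chain and shielded by the axial C10 methyl.

Step 13
Reactants: 20 C3 tosylhydrazone
Product: 21 C8 ketone with C3 as CH2
Conditions: catecholborane, CHCl3, 0 °C; then NaOAc·3H2O, 60 °C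
Reagents that add atoms: none
Why: Tosylhydrazone reduction (hydride addition to C=N, loss of sulfinate, loss of N2 from the diazene) removes the C3 carbonyl helper and should leave the hindered C8 ketone, the alkene and the esters untouched.

Step 14
Reactants: 21 C8 ketone
Product: 22 exocyclic alkene (C8=C17), TBS ether
Conditions: Ph3PCH3Br, KOtBu, PhMe, 80 °C
Reagents that add atoms: methyltriphenylphosphonium bromide, C[P+](c1ccccc1)(c1ccccc1)c1ccccc1.[Br-]
Why: Wittig methylenation of the hindered ketone installs the exocyclic methylene, and C9 stays in its thermodynamically preferred equatorial configuration under the basic conditions.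

Step 15
Reactants: 22 TBS ether
Product: 23 2-substituted allylic alcohol
Conditions: Bu4NF, THF, 0 → 25 °C
Reagents that add atoms: none
Why: Fluoride-mediated desilylation frees the C16 alcohol without affecting the ester or the alkenes.

Step 16
Reactants: 23 allylic alcohol
Product: 24 (13S)-epoxy alcohol
Conditions: Ti(OiPr)4 (cat.), L-(+)-diethyl tartrate, t-BuOOH, 4 Å molecular sieves, CH2Cl2, −20 °C
Reagents that add atoms: tert-butyl hydroperoxide, CC(C)(C)OO
Why: Sharpless asymmetric epoxidation is reagent-controlled (the L-(+)-tartrate should give the (S)-configured C13, as for other 2-substituted allyl alcohols) and selective for the allylic alcohol over the exocyclic alkene.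

Step 17
Reactants: 24 epoxy alcohol
Product: 25 target compound
Conditions: Me3SI (5 equiv), n-BuLi (4.8 equiv), THF, −10 → 25 °C
Reagents that add atoms: trimethylsulfonium iodide, C[S+](C)C.[I-]
Why: Epoxide-to-allylic-alcohol homologation: dimethylsulfonium methylide opens the epoxide at its CH2 terminus and a second equivalent of ylide eliminates dimethyl sulfide, giving the vinyl carbinol with the C13–O bond untouched (a Payne rearrangement of the alkoxide would lead to the same product).

**Compound list**
1 | 2-methylidenepropane-1,3-diol | C=C(CO)CO | starting material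
2 | 2-{[(tert-butyldimethylsilyl)oxy]methyl}prop-2-en-1-ol | C=C(CO)CO[Si](C)(C)C(C)(C)C | intermediate
3 | {[2-(bromomethyl)prop-2-en-1-yl]oxy}(tert-butyl)dimethylsilane | C=C(CBr)CO[Si](C)(C)C(C)(C)C | intermediate
4 | methyl 4,4-dimethoxybutanoate | COC(OC)CCC(=O)OC | starting material
5 | 4,4-dimethoxybutanal | COC(OC)CCC=O | intermediate
6 | 3-(triphenylphosphoranylidene)butan-2-one | CC(=O)C(C)=P(c1ccccc1)(c1ccccc1)c1ccccc1 | starting material
7 | (3E)-7,7-dimethoxy-3-methylhept-3-en-2-one | COC(OC)CC/C=C(C)/C(C)=O | intermediate
8 | (6E)-1-{[tert-butyl(dimethyl)silyl]oxy}-10,10-dimethoxy-6-methyl-2-methylidenedec-6-en-5-one | COC(OC)CC/C=C(C)/C(=O)CCC(=C)CO[Si](C)(C)C(C)(C)C | intermediate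
9 | (5R,6E)-1-{[tert-butyl(dimethyl)silyl]oxy}-10,10-dimethoxy-6-methyl-2-methylidenedec-6-en-5-ol | COC(OC)CC/C=C(C)/[C@H](O)CCC(=C)CO[Si](C)(C)C(C)(C)C | intermediate
10 | 3-methoxy-2-methyl-3-oxopropanoic acid (monomethyl methylmalonate, racemic) | COC(=O)C(C)C(=O)O | starting material
11 | (5R,6E)-1-{[tert-butyl(dimethyl)silyl]oxy}-10,10-dimethoxy-6-methyl-2-methylidenedec-6-en-5-yl methyl 2-methylpropanedioate (both epimers at the malonate carbon) | COC(OC)CC/C=C(C)/[C@H](OC(=O)C(C)C(=O)OC)CCC(=C)CO[Si](C)(C)C(C)(C)C | intermediate
12 | (Z)-trimethylsilyl ketene acetal of 11 (CO2CH3 cis to OSiMe3) | COC(OC)CC/C=C(C)/[C@H](O/C(O[Si](C)(C)C)=C(\C)C(=O)OC)CCC(=C)CO[Si](C)(C)C(C)(C)C | intermediate (not isolated)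
13 | trimethylsilyl ester of acid 14 | COC(OC)CC[C@H]([C@@](C)(C(=O)OC)C(=O)O[Si](C)(C)C)/C(C)=C/CCC(=C)CO[Si](C)(C)C(C)(C)C | intermediate (not isolated)
14 | (2R)-2-[(4S,5E)-10-{[tert-butyl(dimethyl)silyl]oxy}-1,1-dimethoxy-5-methyl-9-methylidenedec-5-en-4-yl]-3-methoxy-2-methyl-3-oxopropanoic acid (labdane C4 = R, C5 = S) | COC(OC)CC[C@H]([C@@](C)(C(=O)OC)C(=O)O)/C(C)=C/CCC(=C)CO[Si](C)(C)C(C)(C)C | intermediate
15 | acid chloride of 14 (same configuration) | COC(OC)CC[C@H]([C@@](C)(C(=O)OC)C(=O)Cl)/C(C)=C/CCC(=C)CO[Si](C)(C)C(C)(C)C | intermediate (not isolated)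
16 | methyl (2R)-2-[(4S,5E)-10-{[tert-butyl(dimethyl)silyl]oxy}-1,1-dimethoxy-5-methyl-9-methylidenedec-5-en-4-yl]-2-methyl-3-oxopent-4-enoate | COC(OC)CC[C@H]([C@@](C)(C(=O)OC)C(=O)C=C)/C(C)=C/CCC(=C)CO[Si](C)(C)C(C)(C)C | intermediate
17 | methyl (2R)-2-[(4S,5E)-10-{[tert-butyl(dimethyl)silyl]oxy}-5-methyl-9-methylidene-1-oxodec-5-en-4-yl]-2-methyl-3-oxopent-4-enoate | O=CCC[C@H]([C@@](C)(C(=O)OC)C(=O)C=C)/C(C)=C/CCC(=C)CO[Si](C)(C)C(C)(C)C | intermediate
18 | methyl (1R,4aR,5R,8aS)-5-[3-({[tert-butyl(dimethyl)silyl]oxy}methyl)but-3-en-1-yl]-1,4a-dimethyl-2,6-dioxodecahydronaphthalene-1-carboxylate (C9 epimer of 19) | C=C(CO[Si](C)(C)C(C)(C)C)CC[C@H]1C(=O)CC[C@H]2[C@@]1(C)CCC(=O)[C@]2(C)C(=O)OC | intermediate (not isolated)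
19 | methyl (1R,4aR,5S,8aS)-5-[3-({[tert-butyl(dimethyl)silyl]oxy}methyl)but-3-en-1-yl]-1,4a-dimethyl-2,6-dioxodecahydronaphthalene-1-carboxylate | C=C(CO[Si](C)(C)C(C)(C)C)CC[C@@H]1C(=O)CC[C@H]2[C@@]1(C)CCC(=O)[C@]2(C)C(=O)OC | intermediate
20 | 2-(p-toluenesulfonylhydrazone) of 19 (hydrazone at labdane C3; ring configuration as in 19) | C=C(CO[Si](C)(C)C(C)(C)C)CC[C@@H]1C(=O)CC[C@H]2[C@@]1(C)CCC(=NNS(=O)(=O)c3ccc(C)cc3)[C@]2(C)C(=O)OC | intermediate
21 | methyl (1S,4aR,5S,8aS)-5-[3-({[tert-butyl(dimethyl)silyl]oxy}methyl)but-3-en-1-yl]-1,4a-dimethyl-6-oxodecahydronaphthalene-1-carboxylate | C=C(CO[Si](C)(C)C(C)(C)C)CC[C@@H]1C(=O)CC[C@H]2[C@@]1(C)CCC[C@]2(C)C(=O)OC | intermediate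
22 | methyl (1S,4aS,5R,8aS)-5-[3-({[tert-butyl(dimethyl)silyl]oxy}methyl)but-3-en-1-yl]-1,4a-dimethyl-6-methylidenedecahydronaphthalene-1-carboxylate | C=C(CO[Si](C)(C)C(C)(C)C)CC[C@@H]1C(=C)CC[C@H]2[C@@]1(C)CCC[C@]2(C)C(=O)OC | intermediate
23 | methyl (1S,4aS,5R,8aS)-5-[3-(hydroxymethyl)but-3-en-1-yl]-1,4a-dimethyl-6-methylidenedecahydronaphthalene-1-carboxylate | C=C(CO)CC[C@@H]1C(=C)CC[C@H]2[C@@]1(C)CCC[C@]2(C)C(=O)OC | intermediate
24 | methyl (1S,4aS,5R,8aS)-5-{2-[(2S)-2-(hydroxymethyl)oxiran-2-yl]ethyl}-1,4a-dimethyl-6-methylidenedecahydronaphthalene-1-carboxylate | O1C[C@@]1(CO)CC[C@@H]2C(=C)CC[C@H]3[C@@]2(C)CCC[C@]3(C)C(=O)OC | intermediate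
25 | methyl (1S,4aS,5R,8aS)-5-[(3R)-3-hydroxy-3-(hydroxymethyl)pent-4-en-1-yl]-1,4a-dimethyl-6-methylidenedecahydronaphthalene-1-carboxylate (labdane 4S,5S,9R,10S,13R) | C=C[C@@](O)(CO)CC[C@@H]1C(=C)CC[C@H]2[C@@]1(C)CCC[C@]2(C)C(=O)OC | target

Total steps: 17. Longest linear sequence: 15 steps (steps 3 to 17).

**Steps most likely to fail**

1. Step 11 (radical bicyclization, proposed new method). The acyl or the C10 radical may take hydrogen before it cyclizes, the thiol may be consumed by addition to the vinyl ketone, or ring A may close on the wrong face to give the cis fusion. Fallback with known chemistry, forming the rings one at a time: from 17, SnBr4 in CH2Cl2 at −78 °C should effect a carbonyl–alkene (Prins) cyclization with bromide capture, giving ring B as the tertiary bromide bromohydrin F1. Bu3SnH/AIBN under slow addition in PhH at 80 °C then generates the C10 radical from the C–Br bond, which closes ring A by 6-endo conjugate addition to the vinyl ketone to give hydroxy ketone F2. Dess–Martin oxidation of the C8 alcohol and DBU equilibration at C9 return to 19.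

2. Step 12 (mono-tosylhydrazone). Discrimination between the two ketones may be insufficient, with condensation at C8 or at both carbonyls. Fallback that keeps C8 at the alcohol level while C3 is removed: from 17 through bromohydrin F1 and hydroxy ketone F2 as above, the only ketone of F2 is condensed with TsNHNH2 to tosylhydrazone F3, which is reduced with catecholborane/NaOAc to alcohol F4. Dess–Martin oxidation followed by DBU then gives 21.

3. Step 8 (Ireland–Claisen). Diastereocontrol at C4 may erode through scrambling of the ketene acetal geometry at the temperature needed or through a competing boat transition state, and the half-acid may decarboxylate on work-up. Fallback that fixes the geometry in an enol ether: from 9, acid-catalysed alkoxy exchange with methyl (E)-3-methoxy-2-methylbut-2-enoate (pyridinium p-toluenesulfonate, PhMe, 110 °C, removal of methanol) gives (E)-enol ether F5. Its thermal Claisen rearrangement (chair, CO2CH3 equatorial) gives methyl ketone F6 with the same C4/C5 configuration. LiN(SiMe3)2/Me3SiCl followed by dimethylmethylideneammonium iodide (Mannich reaction) gives amino ketone F7, and CH3I then NaHCO3 eliminates to vinyl ketone 16.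

**Further compounds**
F1 | step 11 | bromohydrin: ring B closed, C8–OH, C10–Br (mixture at C8, C9, C10; C4 and C5 as in 17) | OC1CC[C@H]([C@@](C)(C(=O)OC)C(=O)C=C)C(C)(Br)C1CCC(=C)CO[Si](C)(C)C(C)(C)C
F2 | step 11 | trans-decalin hydroxy ketone: C3 ketone, C8–OH (mixture at C8 and C9) | C=C(CO[Si](C)(C)C(C)(C)C)CCC1C(O)CC[C@H]2[C@@]1(C)CCC(=O)[C@]2(C)C(=O)OC
F3 | step 12 | C3 tosylhydrazone of F2 | C=C(CO[Si](C)(C)C(C)(C)C)CCC1C(O)CC[C@H]2[C@@]1(C)CCC(=NNS(=O)(=O)c3ccc(C)cc3)[C@]2(C)C(=O)OC
F4 | step 12 | C8 alcohol with C3 as CH2 (mixture at C8 and C9) | C=C(CO[Si](C)(C)C(C)(C)C)CCC1C(O)CC[C@H]2[C@@]1(C)CCC[C@]2(C)C(=O)OC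
F5 | step 8 | (E)-enol ether of 9 with methyl 2-methyl-3-oxobutanoate (CO2CH3 trans to the allyloxy group) | COC(OC)CC/C=C(C)/[C@H](O/C(C)=C(\C)C(=O)OC)CCC(=C)CO[Si](C)(C)C(C)(C)C
F6 | step 8 | methyl ketone analogue of 16 (C3 acetyl; C4 and C5 as in 16) | COC(OC)CC[C@H]([C@@](C)(C(=O)OC)C(C)=O)/C(C)=C/CCC(=C)CO[Si](C)(C)C(C)(C)C
F7 | step 8 | Mannich base of F6 (C3 ketone with CH2CH2N(CH3)2) | COC(OC)CC[C@H]([C@@](C)(C(=O)OC)C(=O)CCN(C)C)/C(C)=C/CCC(=C)CO[Si](C)(C)C(C)(C)C
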